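Retrosynthetic overview
1. Numbering (cembrane): C1 carries the side chain C15H(C17H3)–C16(=O); C3–O is the lactone oxygen, C4 the carbinol (C18), C7 bears OOH, C8=C19H2, C11–C12 is the epoxide (C20), and C13–C14 is the CH2–CH2 link. The last disconnections are a Schenck ene reaction (C7–OOH/C8=C19 from E-C7=C8–CH3) and a δ-lactone formed by carboxylate opening of a (3S,4S)-epoxide at C3.
2. The propionate unit C15–C17 and the stereocentres C1/C15 come from an Ireland–Claisen rearrangement across C13(O)–C14=C1 inside the preformed 14-membered ring. The C13 oxygen ends up in the lactone carboxyl, and C13=C14 is then saturated.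
3. Key disconnection C13–C14: the carbocycle is closed by intramolecular (E)-alkenylzinc addition of the C14≡C1 alkyne terminus to the C13 aldehyde of an acyclic C17 bis-epoxy ynal.
4. Enabling feature: C13 sits on the quaternary epoxide carbon C12, so the aldehyde cannot enolize and is facially biased, and C13(OH)–C14=C1 is exactly the allylic alcohol that relays oxygen and chirality to C1. The ynal comes from (2E,6E)-farnesol, whose two allylic termini (C2, C13) allow two tartrate-controlled epoxidations that fix C3, C4, C11 and C12.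
5. Ring order: both epoxides on the open chain, then the 14-membered carbocycle (step 7), then the δ-lactone (step 11); the hydroperoxide comes last.

Key step: step 7

Remark: (2E,6E)-farnesol is taken as the pure E,E isomer and all named reagents as purchasable; positions are numbered as in line 1 throughout.

Step 1
Reactants: 1 (2E,6E)-farnesol
Product: 2 (2S,3S)-2,3-epoxyfarnesol (the 3S,4S-epoxide in target numbering)
Conditions: Ti(OiPr)4 (cat.), L-(+)-diethyl tartrate (cat.), t-BuOOH, 4 Å MS, CH2Cl2, −20 °C
Reagents that add atoms: tert-butyl hydroperoxide CC(C)(C)OO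
Why: Katsuki–Sharpless asymmetric epoxidation is directed by the allylic hydroxyl, so only the C3=C4 olefin reacts, and the L-(+)-tartrate ligand delivers oxygen to the face that gives the (2S,3S)-epoxy alcohol, i.e. the (3S,4S)-epoxide that later suffers inversion at C3.

Step 2
Reactants: 2 (2S,3S)-2,3-epoxyfarnesol; 3 trimethylsilylacetylene
Product: 5 silyl enyne epoxide (Me3Si–C14≡C1–C2H2 attached to the 3,4-epoxide), via epoxyfarnesyl triflate 4 (not isolated)
Conditions: Tf2O, 2,6-lutidine, CH2Cl2, −78 °C; crude triflate at once to Me3SiC≡CLi (from 3, n-BuLi), THF/DMPU, −78 to −30 °C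
Reagents that add atoms: trifluoromethanesulfonic anhydride (its CF3SO2 group stays in intermediate 4 only) O=S(=O)(OS(=O)(=O)C(F)(F)F)C(F)(F)F
Why: Alkylation of a lithium acetylide by a primary triflate (SN2 at C2) is far faster at −78 °C than attack on the trisubstituted epoxide, so C1 and C14 are attached with the epoxide stereocentres untouched.

Step 3
Reactants: 5 silyl enyne epoxide
Product: 6 (E)-allylic alcohol (HO–C13H2 on the terminal olefin)
Conditions: SeO2 (cat.), t-BuOOH, salicylic acid (cat.), CH2Cl2, 0 °C to rt
Reagents that add atoms: tert-butyl hydroperoxide (terminal oxidant; the oxygen is relayed through SeO2) CC(C)(C)OO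
Why: SeO2/t-BuOOH allylic oxidation (ene reaction, then [2,3]-shift) attacks the more accessible terminal trisubstituted olefin and, by its known preference, the methyl group trans to the chain, which should give the (E)-allylic alcohol at C13 needed for the second directed epoxidation.

Step 4
Reactants: 6 (E)-allylic alcohol
Product: 7 terminal alkyne (HC14≡C1) with the free C13 allylic alcohol
Conditions: K2CO3 (cat.), MeOH, rt
Reagents that add atoms: none
Why: Methanolysis of the alkynyl C–Si bond under catalytic carbonate frees the terminal alkyne; the 3,4-epoxide has no neighbouring hydroxyl and is inert to these conditions.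

Step 5
Reactants: 7 terminal alkyne allylic alcohol
Product: 8 bis-epoxy alkynol ((3S,4S)- and (11S,12S)-epoxides, HO–C13H2)
Conditions: Ti(OiPr)4 (cat.), L-(+)-diethyl tartrate (cat.), t-BuOOH, 4 Å MS, CH2Cl2, −20 °C
Reagents that add atoms: tert-butyl hydroperoxide CC(C)(C)OO
Why: A second Katsuki–Sharpless epoxidation, again hydroxyl-directed and therefore blind to the C7=C8 olefin and the alkyne, uses the same L-(+)-tartrate to give the (11S,12S)-epoxide of the target.

Step 6
Reactants: 8 bis-epoxy alkynol
Product: 9 bis-epoxy ynal (C13 aldehyde on the quaternary epoxide carbon C12)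
Conditions: TEMPO (cat.), PhI(OAc)2, CH2Cl2, rt
Reagents that add atoms: none
Why: Oxoammonium (TEMPO) oxidation of the primary alcohol stops at the aldehyde, and since C12 is quaternary the epoxy aldehyde can neither enolize nor epimerize.

Step 7
Reactants: 9 bis-epoxy ynal
Product: 13 macrocyclic (13S)-allylic alcohol (14-membered carbocycle; E-C14=C1), via alkenyldicyclohexylborane 10 (not isolated), via alkenyl(ethyl)zinc 11 (not isolated), via ethylzinc alkoxide 12 (not isolated)
Conditions: Cy2BH, toluene, 0 °C; this solution added over 6 h to Et2Zn and (−)-3-exo-(dimethylamino)isoborneol (10 mol%), toluene, 0 °C (final about 5 mM); pH 7 buffer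
Reagents that add atoms: dicyclohexylborane (boron stays in intermediate 10 only) B(C1CCCCC1)C1CCCCC1; diethylzinc (zinc and ethyl stay in intermediates 11 and 12 only) CC[Zn]CC
Why: Cy2BH adds syn and anti-Markovnikov to the terminal alkyne of 9 to give (E)-alkenylborane 10, boron–zinc exchange with Et2Zn gives alkenyl(ethyl)zinc 11, and within the chiral zinc amino-alkoxide formed from the isoborneol ligand the alkenyl group adds to the C13 aldehyde to give alkoxide 12, which is hydrolysed to 13. The closest known reaction type is the one-pot hydroboration/transmetalation/amino-alcohol-catalysed alkenylzinc cyclization of ω-alkynals to macrocyclic (E)-allylic alcohols. The 14-membered carbocycle is closed by 1,2-addition of C14 to the exocyclic C13=O (14-exo-trig) under slow-addition pseudo-dilution. C13 should be set as S by the ligand, which delivers the zinc-bound carbon to the Si face of aldehydes, reinforced by the Felkin–Anh/Cornforth bias of the 2-methyl-2,3-epoxy aldehyde (attack anti to the epoxide C–O, past the C20 methyl) to give the anti epoxy alcohol, while the E geometry of C14=C1 follows from syn hydroboration. The step needs alkyne-over-aldehyde chemoselectivity in the hydroboration, alkenyl-over-ethyl transfer and ring closure over oligomerization: the aldehyde is neopentyl-like, dialkylboranes leave the trisubstituted C7=C8 olefin and the trisubstituted epoxides alone at 0 °C, an sp2 carbon leaves zinc much faster than ethyl, and the substrate is fed slowly.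

Step 8
Reactants: 13 macrocyclic (13S)-allylic alcohol; 14 propionic anhydride
Product: 15 macrocyclic (13S)-allylic propionate
Conditions: Et3N, DMAP (cat.), CH2Cl2, 0 °C to rt
Reagents that add atoms: none
Why: DMAP-catalysed acylation of the secondary allylic alcohol installs, with retention at C13, the propionate that will become C15–C17.

Step 9
Reactants: 15 macrocyclic (13S)-allylic propionate
Product: 19 (15S)-propanoic acid side chain on C1 of the macrocycle (E-C13=C14; both epoxides intact), via lithium enolate 16 (not isolated), via silyl ketene acetal 17 (not isolated), via trimethylsilyl ester 18 (not isolated)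
Conditions: LiN(iPr)2, THF, −78 °C; Me3SiCl/Et3N; −78 °C to rt; aq. NaHCO3/MeOH, then pH 5–6 citrate buffer, 0 °C; acid used at once
Reagents that add atoms: chlorotrimethylsilane (silicon stays in intermediates 17 and 18 only) C[Si](C)(C)Cl
Why: Ireland–Claisen rearrangement: kinetic deprotonation in THF gives the (E)-enolate (methyl cis to the allylic oxygen), and the chair [3,3] transition state with the ring carbon C12 pseudo-equatorial transfers the C13–O bond suprafacially into the new C1–C15 bond, which should set C1 (target configuration) from the (13S) carbinol and C15 as S (anti) from the enolate geometry while the olefin moves to E-C13=C14.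

Step 10
Reactants: 19 unsaturated epoxy acid
Product: 20 saturated epoxy acid (C13H2–C14H2; 1R,15S)
Conditions: 2-nitrobenzenesulfonylhydrazide (excess, in portions), Et3N, CH2Cl2, rt
Reagents that add atoms: none
Why: Diimide transfers H2 in a concerted syn fashion to the 1,2-disubstituted C13=C14 olefin much faster than to the trisubstituted C7=C8 olefin and, unlike metal catalysts, does not hydrogenolyse or isomerize the allylic epoxide, while the amine keeps the acid as its unreactive carboxylate.

Step 11
Reactants: 20 saturated epoxy acid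
Product: 21 hydroxy δ-lactone (1R,3R,4S,11S,12S,15S; E-C7=C8)
Conditions: Cs2CO3, DMF, 60 °C; then pH 6 buffer
Reagents that add atoms: none
Why: Intramolecular SN2 opening of the 3,4-epoxide by the carboxylate (6-exo-tet) occurs at the secondary carbon C3 with inversion, which should give the (3R) lactone oxygen and leave the (4S) tertiary alkoxide as the C4 hydroxyl; the 11,12-epoxide has no nucleophile within reach of a small ring.

Step 12
Reactants: 21 hydroxy δ-lactone
Product: 22 target hydroperoxide CNP0319766.2
Conditions: O2, hν (visible), 5,10,15,20-tetraphenylporphyrin (cat.), CH2Cl2, −20 to 0 °C; no reductive work-up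
Reagents that add atoms: dioxygen O=O
Why: Schenck ene reaction of singlet oxygen with the only remaining olefin: the perepoxide forms on the more substituted side of the E-C7=C8 bond and abstraction of a hydrogen from the freely rotating C19 methyl places the hydroperoxide at C7 and the double bond at C8=C19, with oxygen approaching the outer face of the macrocyclic olefin, which is expected to give the (7S) configuration.

Compound list
1 | (2E,6E)-farnesol | OC/C=C(C)/CC/C=C(C)/CCC=C(C)C | starting material
2 | (2S,3S)-2,3-epoxyfarnesol | OC[C@@H]1O[C@@]1(C)CC/C=C(C)/CCC=C(C)C | intermediate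
3 | trimethylsilylacetylene | C#C[Si](C)(C)C | starting material
4 | (2S,3S)-2,3-epoxyfarnesyl trifluoromethanesulfonate | FC(F)(F)S(=O)(=O)OC[C@@H]1O[C@@]1(C)CC/C=C(C)/CCC=C(C)C | intermediate
5 | open-chain silyl enyne: Me3Si–C14≡C1–C2H2, (3S,4S)-3,4-epoxide, E-C7=C8, C11=C12(CH3)2 | C[Si](C)(C)C#CC[C@@H]1O[C@@]1(C)CC/C=C(C)/CCC=C(C)C | intermediate
6 | as 5 with the terminal olefin oxidized to the (11E)-allylic alcohol HO–C13H2 | C[Si](C)(C)C#CC[C@@H]1O[C@@]1(C)CC/C=C(C)/CC/C=C(C)/CO | intermediate
7 | as 6 with a free terminal alkyne HC14≡C1 | C#CC[C@@H]1O[C@@]1(C)CC/C=C(C)/CC/C=C(C)/CO | intermediate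
8 | bis-epoxy alkynol: (3S,4S)- and (11S,12S)-epoxides, E-C7=C8, HO–C13H2, HC14≡C1 | C#CC[C@@H]1O[C@@]1(C)CC/C=C(C)/CC[C@@H]1O[C@@]1(C)CO | intermediate
9 | bis-epoxy ynal: as 8 with C13 as the aldehyde (epoxide configurations unchanged) | C#CC[C@@H]1O[C@@]1(C)CC/C=C(C)/CC[C@@H]1O[C@@]1(C)C=O | intermediate
10 | (E)-alkenyldicyclohexylborane at C14 of 9 | C1CCCCC1B(C1CCCCC1)/C=C/C[C@@H]1O[C@@]1(C)CC/C=C(C)/CC[C@@H]1O[C@@]1(C)C=O | intermediate
11 | (E)-alkenyl(ethyl)zinc at C14 of 9 | CC[Zn]/C=C/C[C@@H]1O[C@@]1(C)CC/C=C(C)/CC[C@@H]1O[C@@]1(C)C=O | intermediate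
12 | ethylzinc alkoxide of 13 | CC[Zn]O[C@H]1/C=C/C[C@@H]2O[C@@]2(C)CC/C=C(C)/CC[C@@H]2O[C@]21C | intermediate
13 | 14-membered carbocycle: (13S)-carbinol, E-C14=C1, (3S,4S)- and (11S,12S)-epoxides, E-C7=C8 | O[C@H]1/C=C/C[C@@H]2O[C@@]2(C)CC/C=C(C)/CC[C@@H]2O[C@]21C | intermediate
14 | propionic anhydride | CCC(=O)OC(=O)CC | starting material
15 | propionate ester of 13 at the C13 oxygen | CCC(=O)O[C@H]1/C=C/C[C@@H]2O[C@@]2(C)CC/C=C(C)/CC[C@@H]2O[C@]21C | intermediate
16 | lithium (E)-enolate of 15 (methyl cis to the allylic oxygen) | [Li+].C/C=C(/[O-])O[C@H]1/C=C/C[C@@H]2O[C@@]2(C)CC/C=C(C)/CC[C@@H]2O[C@]21C | intermediate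
17 | trimethylsilyl ketene acetal of 15 (methyl trans to OSiMe3) | C/C=C(/O[Si](C)(C)C)O[C@H]1/C=C/C[C@@H]2O[C@@]2(C)CC/C=C(C)/CC[C@@H]2O[C@]21C | intermediate
18 | trimethylsilyl ester of 19 | C[C@H](C(=O)O[Si](C)(C)C)[C@H]1C[C@@H]2O[C@@]2(C)CC/C=C(C)/CC[C@@H]2O[C@@]2(C)/C=C/1 | intermediate
19 | (15S)-2-(macrocyclyl)propanoic acid: side chain on C1 (target configuration), E-C13=C14, both epoxides, E-C7=C8 | C[C@H](C(=O)O)[C@H]1C[C@@H]2O[C@@]2(C)CC/C=C(C)/CC[C@@H]2O[C@@]2(C)/C=C/1 | intermediate
20 | as 19 with C13H2–C14H2 saturated (1R,15S) | C[C@H](C(=O)O)[C@H]1C[C@@H]2O[C@@]2(C)CC/C=C(C)/CC[C@@H]2O[C@@]2(C)CC1 | intermediate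
21 | deoxy precursor: (1R,3R,4S,11S,12S,15S)-δ-lactone (O on C3), 4-OH, 11,12-epoxide, E-C7=C8(CH3) | C/C1=C\CC[C@](C)(O)[C@H]2C[C@@H](CC[C@]3(C)O[C@H]3CC1)[C@H](C)C(=O)O2 | intermediate
22 | CNP0319766.2, (1R,3R,4S,7S,11S,12S,15S)-7-hydroperoxy-8(19)-ene | C=C1CC[C@@H]2O[C@@]2(C)CC[C@@H]2C[C@@H](OC(=O)[C@H]2C)[C@@](C)(O)CC[C@@H]1OO | target

Total step count: 12. Longest linear sequence: 12 steps, from (2E,6E)-farnesol.

Steps most likely to fail

Step 7. Ring closure may lose to oligomerization, the borane may reduce the aldehyde before the alkyne is consumed, or the facial selectivity at C13 may be low. The fallback sets out from 8. Hydrozirconation and iodination (Cp2Zr(H)Cl, THF; then I2) should give the (E)-vinyl iodide epoxy alcohol F1, and TEMPO/PhI(OAc)2 the iodo aldehyde F2. A Nozaki–Hiyama–Kishi macrocyclization (CrCl2, NiCl2 cat., DMSO/THF, high dilution) then closes the same C13–C14 bond and should give 13 together with its C13 epimer F3. If the two epimers form, the mixture is oxidized with Dess–Martin periodinane to the macrocyclic epoxy enone F4, and chelation-controlled reduction (Zn(BH4)2, Et2O, −20 °C) should return the anti alcohol 13, where the fallback rejoins the route.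

Step 12. Singlet oxygen may abstract hydrogen from C6 instead of C19 (giving the tertiary C8 hydroperoxide), or may approach the wrong olefin face. The fallback sets out from 21 and fixes C7 with a reagent instead of the ring. Photooxygenation as in step 12, followed in the same flask by PPh3, reduces the C7-epimeric hydroperoxides F5 to the C7 allylic alcohols F6; a tertiary C8 regioisomer is removed at this point. MnO2 oxidizes only the secondary allylic alcohol to the 8(19)-en-7-one F7. Corey–Bakshi–Shibata reduction with the (S)-2-methyl-oxazaborolidine and catecholborane should give the (7R)-alcohol F8, and mesylation (Ms2O, Et3N, −20 °C) the (7R)-mesylate F9. SN2 displacement with the potassium salt of 2-methoxyprop-2-yl hydroperoxide (KOtBu, DMF, 0 °C) should give, with inversion, the (7S)-peroxyketal F10, and aqueous acetic acid unmasks 22.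

Step 9. The amide base or the silyl chloride may open or eliminate an epoxide, or a boat transition state may erode control at C15. The fallback sets out from 13 and skips step 8. Eschenmoser–Claisen rearrangement with 1,1-dimethoxy-N,N-dimethylpropan-1-amine (xylene, 130 °C, neutral) should give the γ,δ-unsaturated N,N-dimethylamide F11 with the same suprafacial C13-to-C1 transfer. Diimide (2-nitrobenzenesulfonylhydrazide, Et3N) gives the saturated amide F12. Camphorsulfonic acid in wet CH2Cl2 then lets the amide oxygen open the 3,4-epoxide at C3, and hydrolysis of the iminium lactone releases dimethylamine and returns the route to 21; a C15 epimer would be equilibrated there with base to the all-equatorial lactone.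

Further compounds
F1 | step 7 | (E)-vinyl iodide epoxy alcohol (I–C14H=C1H, HO–C13H2) | I/C=C/C[C@@H]1O[C@@]1(C)CC/C=C(C)/CC[C@@H]1O[C@@]1(C)CO
F2 | step 7 | (E)-vinyl iodide epoxy aldehyde | I/C=C/C[C@@H]1O[C@@]1(C)CC/C=C(C)/CC[C@@H]1O[C@@]1(C)C=O
F3 | step 7 | C13 epimer of 13 | O[C@@H]1/C=C/C[C@@H]2O[C@@]2(C)CC/C=C(C)/CC[C@@H]2O[C@]21C
F4 | step 7 | macrocyclic epoxy enone (C13 ketone, E-C14=C1) | O=C1/C=C/C[C@@H]2O[C@@]2(C)CC/C=C(C)/CC[C@@H]2O[C@]21C
F5 | step 12 | C7-epimeric 7-hydroperoxides (22 and its C7 epimer) | C=C1CC[C@@H]2O[C@@]2(C)CC[C@@H]2C[C@@H](OC(=O)[C@H]2C)[C@@](C)(O)CCC1OO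
F6 | step 12 | C7-epimeric allylic alcohols | C=C1CC[C@@H]2O[C@@]2(C)CC[C@@H]2C[C@@H](OC(=O)[C@H]2C)[C@@](C)(O)CCC1O
F7 | step 12 | 8(19)-en-7-one | C=C1CC[C@@H]2O[C@@]2(C)CC[C@@H]2C[C@@H](OC(=O)[C@H]2C)[C@@](C)(O)CCC1=O
F8 | step 12 | (7R)-allylic alcohol | C=C1CC[C@@H]2O[C@@]2(C)CC[C@@H]2C[C@@H](OC(=O)[C@H]2C)[C@@](C)(O)CC[C@H]1O
F9 | step 12 | (7R)-methanesulfonate | C=C1CC[C@@H]2O[C@@]2(C)CC[C@@H]2C[C@@H](OC(=O)[C@H]2C)[C@@](C)(O)CC[C@H]1OS(C)(=O)=O
F10 | step 12 | (7S)-2-methoxyprop-2-yl peroxide | C=C1CC[C@@H]2O[C@@]2(C)CC[C@@H]2C[C@@H](OC(=O)[C@H]2C)[C@@](C)(O)CC[C@@H]1OOC(C)(C)OC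
F11 | step 9 | N,N-dimethylamide analogue of 19 | CN(C)C(=O)[C@@H](C)[C@H]1C[C@@H]2O[C@@]2(C)CC/C=C(C)/CC[C@@H]2O[C@@]2(C)/C=C/1
F12 | step 9 | N,N-dimethylamide analogue of 20 | CN(C)C(=O)[C@@H](C)[C@H]1C[C@@H]2O[C@@]2(C)CC/C=C(C)/CC[C@@H]2O[C@@]2(C)CC1
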